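**Retrosynthetic overview**

1. Target 25 ⇐ 24 (three aryl MOM ethers removed) ⇐ 23 (ketone from the carbinol) ⇐ 22 (silyl ether); only protecting-group and oxidation-level changes follow the key step.
2. 22 ⇐ one-pot three-component aryne coupling: the C6–CH2 bond forms by addition of alkylmagnesium 18 to the 6,7-aryne of chromene 8, and the C7–prenyl bond by trapping the resulting C7–Mg with prenyl bromide 17.
3. Enabling feature: the contiguous C6 (chain) / C7 (prenyl) / C8 (oxygen) triad on the benzene ring of the chromene. The C8 oxygen (as OMOM) beside Cl-6 makes H-7 the acidic site, polarises the C6≡C7 aryne so that carbon nucleophiles enter at C6, and chelates the C7 carbanion that takes up the prenyl group.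
4. 8 ⇐ 5-chlorosalicylaldehyde 1 + 3-chloro-3-methylbut-1-yne 2 (ether, Baeyer–Villiger, MOM, propargyl Claisen/oxa-6π); 18 ⇐ 2,4-dihydroxybenzaldehyde 9 (MOM, vinyl Grignard, TBS, hydroboration, bromide, Mg).
5. Ring order: both benzene rings are purchased; the 2H-pyran ring of the chromene is closed in step 4; no ring is formed after that.

Key step: step 10

Remark: the target is achiral; the carbinol centre present from 12 to 23 is carried as a racemate (SMILES drawn without descriptor) and is erased by the oxidation in step 12.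

**Route**

Step 1
Reactants: 1 5-chloro-2-hydroxybenzaldehyde; 2 3-chloro-3-methylbut-1-yne
Product: 3 5-chloro-2-[(2-methylbut-3-yn-2-yl)oxy]benzaldehyde
Conditions: CuCl2·2H2O (cat.), DBU, MeCN, 0 °C → rt
Reagents that add atoms: none
Why: Copper-catalysed propargylic substitution lets the phenoxide O-alkylate the tertiary propargylic chloride, the standard entry to aryl 1,1-dimethylpropargyl ethers, and should tolerate the ortho aldehyde.

Step 2
Reactants: 3 5-chloro-2-[(2-methylbut-3-yn-2-yl)oxy]benzaldehyde
Product: 5 5-chloro-2-[(2-methylbut-3-yn-2-yl)oxy]phenol, via aryl formate 4 (not isolated)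
Conditions: mCPBA, NaHCO3, CH2Cl2, rt; then K2CO3 (cat.), MeOH, rt
Reagents that add atoms: mCPBA (3-chloroperoxybenzoic acid), OOC(=O)c1cccc(Cl)c1
Why: Baeyer–Villiger oxidation of an ortho-alkoxybenzaldehyde should proceed with aryl migration to the formate, which mild methanolysis cleaves to the phenol, while the terminal alkyne reacts only slowly with peracid.

Step 3
Reactants: 5 5-chloro-2-[(2-methylbut-3-yn-2-yl)oxy]phenol
Product: 6 4-chloro-2-(methoxymethoxy)-1-[(2-methylbut-3-yn-2-yl)oxy]benzene
Conditions: NaH, MOMCl, THF, 0 °C → rt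
Reagents that add atoms: chloromethyl methyl ether (MOMCl), COCCl
Why: Williamson-type O-alkylation of the sodium phenoxide installs the acetal that later directs the lithiation and chelates the C7 metal.

Step 4
Reactants: 6 4-chloro-2-(methoxymethoxy)-1-[(2-methylbut-3-yn-2-yl)oxy]benzene
Product: 8 6-chloro-8-(methoxymethoxy)-2,2-dimethyl-2H-chromene, via allenylphenol 7 (not isolated)
Conditions: o-xylene, 145 °C
Reagents that add atoms: none
Why: Thermal aryl propargyl ether Claisen rearrangement to the only free ortho carbon should give allenylphenol 7, which closes the 2,2-dimethyl-2H-pyran ring by 1,5-hydrogen shift and oxa-6π electrocyclisation.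

Step 5
Reactants: 9 2,4-dihydroxybenzaldehyde
Product: 10 2,4-bis(methoxymethoxy)benzaldehyde
Conditions: NaH, MOMCl, DMF, 0 °C → rt
Reagents that add atoms: chloromethyl methyl ether (MOMCl), COCCl
Why: Double Williamson-type O-alkylation protects both phenols, including the hydrogen-bonded ortho one, as base-stable acetals compatible with the later organometallic steps.

Step 6
Reactants: 10 2,4-bis(methoxymethoxy)benzaldehyde; 11 vinylmagnesium bromide
Product: 12 rac-1-[2,4-bis(methoxymethoxy)phenyl]prop-2-en-1-ol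
Conditions: THF, 0 °C; then aq. NH4Cl
Reagents that add atoms: none
Why: Grignard 1,2-addition to the aldehyde gives the allylic alcohol as a racemate, and the new carbinol centre needs no control because step 12 oxidises it to the ketone.

Step 7
Reactants: 12 rac-1-[2,4-bis(methoxymethoxy)phenyl]prop-2-en-1-ol
Product: 13 rac-tert-butyl({1-[2,4-bis(methoxymethoxy)phenyl]prop-2-en-1-yl}oxy)dimethylsilane
Conditions: TBSCl, imidazole, DMF, rt
Reagents that add atoms: tert-butyldimethylsilyl chloride (TBSCl), CC(C)(C)[Si](C)(C)Cl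
Why: Imidazole-promoted silylation gives a TBS ether that should survive hydroboration, Grignard formation and the aryne step and is orthogonal to the MOM groups.

Step 8
Reactants: 13 rac-tert-butyl({1-[2,4-bis(methoxymethoxy)phenyl]prop-2-en-1-yl}oxy)dimethylsilane
Product: 15 rac-3-[2,4-bis(methoxymethoxy)phenyl]-3-[(tert-butyldimethylsilyl)oxy]propan-1-ol, via alkylborane 14 (not isolated)
Conditions: 9-BBN, THF, 0 °C → rt; then NaOH, H2O2, 0 °C
Reagents that add atoms: hydrogen peroxide, OO
Why: Hydroboration–oxidation with 9-BBN places boron on the terminal carbon of the monosubstituted alkene (anti-Markovnikov, steric control) and alkaline peroxide converts the C–B bond into the primary alcohol.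

Step 9
Reactants: 15 rac-3-[2,4-bis(methoxymethoxy)phenyl]-3-[(tert-butyldimethylsilyl)oxy]propan-1-ol
Product: 16 rac-{3-bromo-1-[2,4-bis(methoxymethoxy)phenyl]propoxy}(tert-butyl)dimethylsilane
Conditions: CBr4, PPh3, imidazole (cat.), CH2Cl2, 0 °C
Reagents that add atoms: carbon tetrabromide, BrC(Br)(Br)Br
Why: The Appel reaction converts the primary alcohol into the bromide by SN2 displacement of the oxyphosphonium under near-neutral conditions that should spare the benzylic silyl ether and the MOM acetals.

Step 10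
Reactants: 8 6-chloro-8-(methoxymethoxy)-2,2-dimethyl-2H-chromene; 16 rac-{3-bromo-1-[2,4-bis(methoxymethoxy)phenyl]propoxy}(tert-butyl)dimethylsilane; 17 1-bromo-3-methylbut-2-ene (prenyl bromide)
Product: 22 rac-tert-butyl{1-[2,4-bis(methoxymethoxy)phenyl]-3-[8-(methoxymethoxy)-2,2-dimethyl-7-(3-methylbut-2-en-1-yl)-2H-chromen-6-yl]propoxy}dimethylsilane, via alkylmagnesium bromide 18 (not isolated), via aryllithium 19 (not isolated), via chromen-6,7-yne 20 (not isolated), via arylmagnesium bromide 21 (not isolated)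
Conditions: 16 (2 equiv), Mg, THF, rt; separately 8, s-BuLi (1.0 equiv), THF, −78 °C; combine at −78 °C, warm to 0 °C; then CuBr·SMe2 (cat.), 17, −30 °C → rt
Reagents that add atoms: none
Why: s-BuLi removes H-7, the only proton flanked by Cl-6 and the coordinating 8-OMOM group, and on warming aryllithium 19 loses LiCl to give the 6,7-aryne 20; the primary alkylmagnesium bromide 18, present in excess, adds across the strained triple bond (carbomagnesiation) to form the C6–CH2 bond and arylmagnesium 21, whose C7–Mg bond is then allylated by prenyl bromide under Cu(I) catalysis. The closest known reaction type is the three-component coupling of 3-alkoxybenzynes, generated from ortho-lithiated 3-haloanisoles, with Grignard or organolithium reagents followed by electrophilic quench of the 2-alkoxyarylmetal. No ring is closed and no stereocentre is formed; the racemic carbinol centre of 18 is carried through unchanged. The step needs attack at C6 and not C7 of the aryne: the σ-withdrawing 8-oxygen distorts and polarises the aryne so that the nucleophile bonds at the carbon meta to it and the negative charge develops at the ortho carbon, where the MOM oxygen chelates magnesium. It also needs α- and not γ-allylation, which the hindered 2,6-disubstituted arylcopper and the gem-dimethyl terminus of prenyl bromide should secure. The silyl ether, the MOM acetals and the chromene alkene should be inert to the organometallics at these temperatures.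

Step 11
Reactants: 22 rac-tert-butyl{1-[2,4-bis(methoxymethoxy)phenyl]-3-[8-(methoxymethoxy)-2,2-dimethyl-7-(3-methylbut-2-en-1-yl)-2H-chromen-6-yl]propoxy}dimethylsilane
Product: 23 rac-1-[2,4-bis(methoxymethoxy)phenyl]-3-[8-(methoxymethoxy)-2,2-dimethyl-7-(3-methylbut-2-en-1-yl)-2H-chromen-6-yl]propan-1-ol
Conditions: TBAF, THF, 0 °C → rt
Reagents that add atoms: none
Why: Fluoride-induced desilylation, driven by the strong Si–F bond, should free the benzylic alcohol without touching the MOM ethers or the alkenes.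

Step 12
Reactants: 23 rac-1-[2,4-bis(methoxymethoxy)phenyl]-3-[8-(methoxymethoxy)-2,2-dimethyl-7-(3-methylbut-2-en-1-yl)-2H-chromen-6-yl]propan-1-ol
Product: 24 1-[2,4-bis(methoxymethoxy)phenyl]-3-[8-(methoxymethoxy)-2,2-dimethyl-7-(3-methylbut-2-en-1-yl)-2H-chromen-6-yl]propan-1-one
Conditions: Dess–Martin periodinane, NaHCO3, CH2Cl2, 0 °C → rt
Reagents that add atoms: none
Why: Dess–Martin oxidation of the secondary benzylic alcohol under buffered conditions should give the aryl ketone, leave the prenyl and chromene alkenes and the acetals intact, and remove the racemic stereocentre.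

Step 13
Reactants: 24 1-[2,4-bis(methoxymethoxy)phenyl]-3-[8-(methoxymethoxy)-2,2-dimethyl-7-(3-methylbut-2-en-1-yl)-2H-chromen-6-yl]propan-1-one
Product: 25 1-(2,4-dihydroxyphenyl)-3-[8-hydroxy-2,2-dimethyl-7-(3-methylbut-2-en-1-yl)-2H-chromen-6-yl]propan-1-one (CNP0290651.0)
Conditions: HCl (dilute), MeOH, rt
Reagents that add atoms: none
Why: Acid-catalysed transacetalisation to methanol should cleave all three aryl MOM ethers, and dilute acid at room temperature is expected to be too mild for cyclisation of the prenyl group onto the C8 phenol or hydration of the chromene.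

**Compound list**

1 | 5-chloro-2-hydroxybenzaldehyde | O=Cc1cc(Cl)ccc1O | starting material
2 | 3-chloro-3-methylbut-1-yne | C#CC(C)(C)Cl | starting material
3 | 5-chloro-2-[(2-methylbut-3-yn-2-yl)oxy]benzaldehyde | C#CC(C)(C)Oc1ccc(Cl)cc1C=O | intermediate
4 | 5-chloro-2-[(2-methylbut-3-yn-2-yl)oxy]phenyl formate | C#CC(C)(C)Oc1ccc(Cl)cc1OC=O | intermediate
5 | 5-chloro-2-[(2-methylbut-3-yn-2-yl)oxy]phenol | C#CC(C)(C)Oc1ccc(Cl)cc1O | intermediate
6 | 4-chloro-2-(methoxymethoxy)-1-[(2-methylbut-3-yn-2-yl)oxy]benzene | C#CC(C)(C)Oc1ccc(Cl)cc1OCOC | intermediate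
7 | 4-chloro-2-(methoxymethoxy)-6-(3-methylbuta-1,2-dien-1-yl)phenol | COCOc1cc(Cl)cc(C=C=C(C)C)c1O | intermediate
8 | 6-chloro-8-(methoxymethoxy)-2,2-dimethyl-2H-chromene | COCOc1cc(Cl)cc2C=CC(C)(C)Oc12 | intermediate
9 | 2,4-dihydroxybenzaldehyde | O=Cc1ccc(O)cc1O | starting material
10 | 2,4-bis(methoxymethoxy)benzaldehyde | COCOc1ccc(C=O)c(OCOC)c1 | intermediate
11 | vinylmagnesium bromide | C=C[Mg]Br | starting material
12 | rac-1-[2,4-bis(methoxymethoxy)phenyl]prop-2-en-1-ol | C=CC(O)c1ccc(OCOC)cc1OCOC | intermediate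
13 | rac-tert-butyl({1-[2,4-bis(methoxymethoxy)phenyl]prop-2-en-1-yl}oxy)dimethylsilane | C=CC(O[Si](C)(C)C(C)(C)C)c1ccc(OCOC)cc1OCOC | intermediate
14 | rac-9-{3-[2,4-bis(methoxymethoxy)phenyl]-3-[(tert-butyldimethylsilyl)oxy]propyl}-9-borabicyclo[3.3.1]nonane | CC(C)(C)[Si](C)(C)OC(CCB1C2CCCC1CCC2)c1ccc(OCOC)cc1OCOC | intermediate
15 | rac-3-[2,4-bis(methoxymethoxy)phenyl]-3-[(tert-butyldimethylsilyl)oxy]propan-1-ol | OCCC(O[Si](C)(C)C(C)(C)C)c1ccc(OCOC)cc1OCOC | intermediate
16 | rac-{3-bromo-1-[2,4-bis(methoxymethoxy)phenyl]propoxy}(tert-butyl)dimethylsilane | BrCCC(O[Si](C)(C)C(C)(C)C)c1ccc(OCOC)cc1OCOC | intermediate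
17 | 1-bromo-3-methylbut-2-ene (prenyl bromide) | CC(C)=CCBr | starting material
18 | rac-{3-[2,4-bis(methoxymethoxy)phenyl]-3-[(tert-butyldimethylsilyl)oxy]propyl}magnesium bromide | Br[Mg]CCC(O[Si](C)(C)C(C)(C)C)c1ccc(OCOC)cc1OCOC | intermediate
19 | [6-chloro-8-(methoxymethoxy)-2,2-dimethyl-2H-chromen-7-yl]lithium | COCOc1c([Li])c(Cl)cc2C=CC(C)(C)Oc12 | intermediate
20 | 6,7-didehydro-8-(methoxymethoxy)-2,2-dimethyl-2H-chromene (6,7-aryne) | COCOC1=C2OC(C)(C)C=CC2=CC#C1 | intermediate
21 | rac-{6-{3-[2,4-bis(methoxymethoxy)phenyl]-3-[(tert-butyldimethylsilyl)oxy]propyl}-8-(methoxymethoxy)-2,2-dimethyl-2H-chromen-7-yl}magnesium bromide | COCOc1c([Mg]Br)c(CCC(O[Si](C)(C)C(C)(C)C)c2ccc(OCOC)cc2OCOC)cc2C=CC(C)(C)Oc12 | intermediate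
22 | rac-tert-butyl{1-[2,4-bis(methoxymethoxy)phenyl]-3-[8-(methoxymethoxy)-2,2-dimethyl-7-(3-methylbut-2-en-1-yl)-2H-chromen-6-yl]propoxy}dimethylsilane | CC(C)=CCc1c(CCC(O[Si](C)(C)C(C)(C)C)c2ccc(OCOC)cc2OCOC)cc2C=CC(C)(C)Oc2c1OCOC | intermediate
23 | rac-1-[2,4-bis(methoxymethoxy)phenyl]-3-[8-(methoxymethoxy)-2,2-dimethyl-7-(3-methylbut-2-en-1-yl)-2H-chromen-6-yl]propan-1-ol | CC(C)=CCc1c(CCC(O)c2ccc(OCOC)cc2OCOC)cc2C=CC(C)(C)Oc2c1OCOC | intermediate
24 | 1-[2,4-bis(methoxymethoxy)phenyl]-3-[8-(methoxymethoxy)-2,2-dimethyl-7-(3-methylbut-2-en-1-yl)-2H-chromen-6-yl]propan-1-one | CC(C)=CCc1c(CCC(=O)c2ccc(OCOC)cc2OCOC)cc2C=CC(C)(C)Oc2c1OCOC | intermediate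
25 | 1-(2,4-dihydroxyphenyl)-3-[8-hydroxy-2,2-dimethyl-7-(3-methylbut-2-en-1-yl)-2H-chromen-6-yl]propan-1-one | CC(C)=CCc1c(CCC(=O)c2ccc(O)cc2O)cc2c(c1O)OC(C)(C)C=C2 | target

**Totals and risks**

Total step count: 13.
Longest linear sequence: 9 steps (steps 5–9 and 10–13, from 2,4-dihydroxybenzaldehyde 9).

Steps most likely to fail:

Step 10. The aryne may be captured by aryllithium 19 itself (self-coupling) or by adventitious protons instead of the less nucleophilic primary alkyl Grignard, and the hindered arylmagnesium may be allylated incompletely or at the γ-carbon. The fallback forms the same bonds one at a time without an aryne; it sets out from 8 and from alkylborane 14 (prepared from 13 as in the first half of step 8, not oxidised) and returns at 22. Compound 8 is lithiated at C7 (s-BuLi, THF, −78 °C) and, held at −78 °C so that LiCl is not lost, transmetalated with CuBr·SMe2 and allylated with 17 to give 6-chloro-8-(methoxymethoxy)-2,2-dimethyl-7-(3-methylbut-2-en-1-yl)-2H-chromene F1. B-alkyl Suzuki–Miyaura coupling of F1 with 14 (Pd(OAc)2, SPhos, K3PO4, THF/H2O, 65 °C) then makes the C6–CH2 bond and gives 22.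

Step 13. Acid may promote addition of the freed C8 phenol across the neighbouring prenyl double bond, or protonation of the chromene alkene, before the hindered third MOM ether is cleaved. The fallback avoids protic acid by exchanging the protecting groups; it sets out from 24 and returns at 25. TESOTf/2,2′-bipyridyl (CH2Cl2, 0 °C) should convert the three aryl MOM acetals into triethylsilyl ethers under aprotic conditions to give 1-{2,4-bis[(triethylsilyl)oxy]phenyl}-3-{2,2-dimethyl-7-(3-methylbut-2-en-1-yl)-8-[(triethylsilyl)oxy]-2H-chromen-6-yl}propan-1-one F2, and buffered fluoride (TBAF/AcOH, THF, 0 °C) should then free the phenols to give 25.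

Step 2. Hydride rather than aryl migration in the Criegee intermediate (over-oxidation to the acid) or acid-induced loss of the tertiary propargylic ether may erode the oxidation. The fallback brings the C8 oxygen in as a methyl ether and avoids the oxidation; it sets out from 2 and returns at 8. Commercial 4-chloro-2-methoxyphenol is O-alkylated with 2 under the conditions of step 1 to give 4-chloro-2-methoxy-1-[(2-methylbut-3-yn-2-yl)oxy]benzene F3, which is heated as in step 4 to give 6-chloro-8-methoxy-2,2-dimethyl-2H-chromene F4. Nucleophilic demethylation (NaSEt, DMF, 120 °C) gives 6-chloro-2,2-dimethyl-2H-chromen-8-ol F5, and NaH/MOMCl as in step 3 gives 8.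

**Further compounds**

F1 | step 10 | 6-chloro-8-(methoxymethoxy)-2,2-dimethyl-7-(3-methylbut-2-en-1-yl)-2H-chromene | CC(C)=CCc1c(Cl)cc2C=CC(C)(C)Oc2c1OCOC
F2 | step 13 | 1-{2,4-bis[(triethylsilyl)oxy]phenyl}-3-{2,2-dimethyl-7-(3-methylbut-2-en-1-yl)-8-[(triethylsilyl)oxy]-2H-chromen-6-yl}propan-1-one | CC(C)=CCc1c(CCC(=O)c2ccc(O[Si](CC)(CC)CC)cc2O[Si](CC)(CC)CC)cc2C=CC(C)(C)Oc2c1O[Si](CC)(CC)CC
F3 | step 2 | 4-chloro-2-methoxy-1-[(2-methylbut-3-yn-2-yl)oxy]benzene | C#CC(C)(C)Oc1ccc(Cl)cc1OC
F4 | step 2 | 6-chloro-8-methoxy-2,2-dimethyl-2H-chromene | COc1cc(Cl)cc2C=CC(C)(C)Oc12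
F5 | step 2 | 6-chloro-2,2-dimethyl-2H-chromen-8-ol | Oc1cc(Cl)cc2C=CC(C)(C)Oc12
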